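No rate constant is given, so I work from counts and from the readings.

| flask | D | X | remark | time |
|---|---|---|---|---|
| autumn | 0.50 mM | 20 mM | run made earlier |  |
| midnight | 2.7 mM | 20 mM | run made earlier |  |
| winter | 9 mM | 20 mM | run made earlier |  |
| cedar | 0.60 mM | 20.0 mM |  | 5.0 d |
| alder | 1.2 mM | 20.0 mM |  | 5.0 d |
| larch | 2.5 mM | 20.0 mM |  | 5.0 d |
| elm | 5.0 mM | 20.0 mM |  | 5.0 d |
| ash | 10 mM | 20.0 mM |  | 5.0 d |

- autumn (time / d: Q / %): 0.208: 2; 0.417: 0; 0.625: 2; 1.25: 9; 2.50: 27
- midnight (time / d: Q / %): 0.500: 3; 1.04: 4; 1.67: 10; 2.08: 14; 2.50: 21
- winter (time / d: Q / %): 0.208: 3; 0.417: 2; 0.625: 0; 1.25: 4; 2.50: 5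

(scatter of a reading: 1.5 percentage points)

- "hardly changes" means that all values lie within two and a half points (for a concentration: within two and a half percent of the largest)

- [Q] at the end for cedar, alder, larch, elm, ash, in this order
- how that number moves from the first to the last of them (rises, then falls / falls, then rises / rises all the way / falls all the way / hardly changes)

Q is the tris adduct, so each Q holds 3 X. My one quantity is therefore the X ceiling, the charge of X divided by 3, which is 6.67 mM. By this count Q in a flask stays at or under this ceiling, and at or under its charge of D. In ash the charge of D stands above the ceiling, so X is the limiting reagent there. In elm the charge of D stands below it.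

I bracket ash. The autumn run reads 2% at 0.625 d and 27% at 2.50 d, so Q comes after a lag. I read this as a chain of additions.

For the floor, I take the winter yield of 5% at 2.50 d as the nearest reading for ash. If Q does not fall, ash ends at 0.500 mM or above.

For the top, I freeze X at its charge, which is the fastest it can act. A chain of 3 additions then grows at most as the cube of time. Doubling the time multiplies Q by at most 8.00, which gives 4.00 mM, below the ceiling. The bracket is wide, and the single winter reading carries its scatter.

The forecast gives 0.36 mM, 0.66 mM, 1.2 mM, 1.65 mM and 1.3 mM, and says the row rises, then falls. Its ground is “at 10 mM D, X is starved, since 20 mM covers only two additions per D”. Its ash value lies inside my bracket, above the floor and below the top.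

    D + X → E (k = 3.00 /M/h)
    X + E → L (k = 1.80 /M/h)
    X + L → Q (k = 0.830 /M/h)
    D + Q → G (k = 17.0 /M/h)

The flasks end at 0.382 mM, 0.716 mM, 1.27 mM, 1.72 mM and, in ash, 0.967 mM, which lies inside the bracket; the row rises, then falls, turning at 5.3 mM. That turn stands below the ceiling. At 5.00 d ash has X at 16.0% of its charge, with Q at 14.5% of the ceiling. At 50.0 d ash has X at 0.0155% of its charge, yet Q stands at 2.35 mM, below the ceiling. Elm, charged below the ceiling, holds 4.48 mM of Q at 50.0 d, with X at 28.8% of its charge.

The earlier runs and the new flask were generated by integration for an exercise; scatter was added.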